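## Analysis of the target

The target is an isoflavan: a chroman (benzene ring A fused to the dihydropyran ring C) carrying the aryl ring B at C3. C3 is the only stereocentre and is R, so the task is absolute control with no relative stereochemistry. Ring A is a pentasubstituted 1,3,5-trioxygenated benzene whose three oxygens differ (O1 in ring C, 5-OMe, free 7-OH) and whose two carbon substituents (C4 on C4a, the formyl group on C8 between O1 and O7) must be told apart. Ring B is 1,2,3,4-tetrasubstituted: C1' is bonded to C3, C2' carries a free OH, C3' the prenyl group and C4' a methoxy group, while C5' and C6' carry hydrogen. The sensitive groups are: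

- the prenyl alkene ortho to the free 2'-OH, which acid closes to a 2,2-dimethylchroman and hydrogenation saturates;
- the salicylaldehyde, which interferes with carbonyl chemistry and absorbs near-UV light;
- two electron-rich rings that are easily oxidised.

The hard part is C3': electrophilic substitution of a 4-substituted resorcinol monoether goes to C5', so a stepwise route needs directed metalation or a rearrangement and a protecting group on O2' that is normally removed with acid. The strategy rests on the triad C2'(OH)–C3'(prenyl)–C4'(OMe), which has the connectivity of a ketene carbonyl carbon joined to the two carbons of a prenyl-bearing alkynyl methyl ether. C5', C6' and C1' are then the other three carbons of a vinylketene attached to C3, so ring B can be built last from acyclic pieces on a chroman that already holds ring A and the stereocentre.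

## Retrosynthetic reasoning

**26 back to 23 (no skeletal bond cut).** The 7-O–Si bond and the oxidation level of the C8 carbon are adjusted last. The formyl group cannot be carried through: it would compete with aldehyde 15 in the olefination and absorb the light needed for 18. The C8 carbon is therefore carried as a methyl ester, present from the first compound of the route. The ester is inert to every step up to the annulation and keeps the C8 carbon distinct from the C4 carbon without a protecting group. A silyl-protected 8-hydroxymethyl group would serve equally in the annulation, but it cannot be reached cleanly, because reducing the C8 ester before the key step would also reduce the C3 carboxyl of 12. Forward, the order is ester reduction (24), benzylic oxidation (25), then desilylation (26). An ortho-hydroxybenzyl alcohol on the trioxygenated ring is never exposed, and no acid or hydrogenation follows the arrival of the prenyl group.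

**23 back to 18 and 4 (key disconnection).** Ring B is cut at C1'–C2', C2'–C3', C4'–C5' and C5'–C6'. This leaves C2' as the carbonyl carbon and C5' as the diazo carbon of diazo enone 18, C6' and C1' as its alkene, and C3'/C4' as the triple bond of ynol ether 4. Cutting here removes the regiochemical problem of ring B, because the OH, prenyl and OMe positions are fixed by which atoms of 18 and 4 bond. It also dispenses with any protecting group on O2'. The forward reaction must turn 18 into vinylketene 19, add it to 4 with the ketene carbon bonding to the prenyl-bearing carbon, and carry the adduct 20 through 21 and 22 to phenol 23 without disturbing C3.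

**4 back to 1 and 2.** The propargylic–allylic C–C bond is cut, giving acetylide 3 (from chloroacetal 1) and prenyl bromide 2. One operation then delivers a seven-carbon partner that already contains the prenyl group, the C4' oxygen and its methyl group.

**18 back to 13 and 14.** The C=N2 bond is cut first, back to methyl ketone 16 via the activated diketone 17. Diazo transfer onto 16 is preferred to acylating a one-carbon diazo reagent with an enoyl electrophile, which invites dipolar addition across the alkene. The C6'=C1' alkene is then cut, back to aldehyde 15 and ylide 14; 15 comes from alcohol 13. The forward olefination must give the E-alkene, which the later ring closure needs, and must consume the α-branched aldehyde 15 before it can lose its configuration.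

**13 back to 11.** The stereocentre is traced to the C3=C4 double bond of chromene acid 11 (two C–H bonds cut; 12 is the hydrogenation product, 13 its reduction product). Asymmetric hydrogenation fits here because the carboxylate is a handle for the catalyst, and because no prenyl group or other reducible alkene exists yet.

**11 back to 7 and 8.** Ring C is cut at O1–C2 and C3–C4, giving salicylaldehyde 7 and acrolein 8 via chromene aldehyde 9 and its silyl ether 10. Only the hydroxyl next to the formyl group of 7 can close the ring, so the two phenols of ring A are differentiated by this ring closure.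

**7 back to 5.** The C4a–C4 bond (the formyl group) and the 5-O–CH3 bond are cut, leading through 6 to the symmetric ester 5. Because 6 is symmetric, formylation can give only one product. The methylation must pick the hydroxyl para to the ester.

## Alternatives that were turned down

**Alternative 1:** This route disconnects C3–C1' and an extra C4–O2' bond, giving the 2H-chromene A1 and 2-methoxy-1,4-benzoquinone A2. Forward, a chiral titanium–diol Lewis acid would join them in a formal [3+2] addition to the cis-fused pterocarpan A3.

- For: it is convergent, uses cheap partners, forms the C3–aryl bond and the stereocentre in one operation, and needs neither light nor a diazo compound. On these points it is stronger than the chosen route.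
- Against: A3 carries an oxygen at C5' that the target lacks (triflation and reductive removal). Its C4–O2' bond must be cleaved reductively. The Lewis acid is needed in stoichiometric amount with enantioselectivity that is hard to predict for a chromene this electron-rich. Above all, the prenyl group is still missing, and introducing it between O2' and the 4'-methoxy group is the very regiochemical problem of the target, since electrophilic prenylation would go to C5'.

The chosen route offers in return a ring B whose pattern is fixed by construction, and a stereocentre set by catalytic hydrogenation of a simple acid.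

**Alternative 2:** This route disconnects C3–C1' and C4–C4a. Forward, aryllithium A4 and the vinyl boronate A5 form an ate complex, and a palladium catalyst with a chiral ferrocenyl bisphosphine ligand couples it with aryl bromide A6 by 1,2-metallate shift to the secondary boronate A7.

- For: it is a catalytic, enantioselective three-component union that brings in both rings whole. Ring B is accessible by two directed metalations of a resorcinol derivative. On convergence and on access to ring B this route is as strong as or stronger than the chosen one.
- Against: A6 is flanked by two ortho substituents on a very electron-rich ring, and the migrating aryl of A4 also has an ortho substituent, so the metallate shift is asked to join two hindered partners. Aryl bromides are the less favourable electrophiles for this manifold. A7 then needs a one-carbon homologation at boron, oxidation, double desilylation, ring closure onto the phenol, and acid removal of the acetal-type protecting group on O2' next to the prenyl group, which is the one condition the ortho-prenyl phenol tolerates badly.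

The chosen route has a longer linear sequence, but it never protects O2' and exposes the prenyl group to only three mild steps.

**Alternative 3:** This route disconnects ring A at C4a–C5, C4a–C8a, C7–C8 and C6–C7. Forward, irradiation and warming of the acyclic diazo ketone A8, with the ynol ether tethered through O1, would give the isoflavan A9 by the same Wolff/[2+2]/4π/6π cascade run intramolecularly.

- For: two rings form in one step, the tether enforces the regiochemistry, and the free 7-OH emerges directly. In ring-forming economy it is stronger than the chosen route.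
- Against: A8 is hard to reach. It needs an ynol ether of a primary alcohol, a diazo group on a substituted carbon next to a 2-methoxyacryloyl unit, and a separately installed stereocentre. Ring B with its prenyl group and an acid-labile O2' protecting group must be complete before any of this and must survive all of it. Most tellingly, it spends the annulation on ring A, whose oxygenation pattern can be bought, and leaves the congested ring B to stepwise substitution.

The chosen route applies the same annulation where it has regiochemical leverage, and takes ring A from a commercial trihydroxybenzoate.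

Key step: step 11

## Route

Remark: isoflavan numbering (O1, C2–C4, C4a–C8a; ring B primed) is used for all intermediates. The spatial arrangement at C3 is the same from 12 to 26, although the descriptor changes with substituent priorities (S in 12 and 15, R elsewhere). Compounds 1, 2, 5, 8 and 14 are taken as commercial.

Step 1
Reactants: 1 chloroacetaldehyde dimethyl acetal; 2 prenyl bromide (1-bromo-3-methylbut-2-ene)
Product: 4 1-methoxy-5-methylhex-4-en-1-yne, via sodium methoxyethynide 3 (not isolated)
Conditions: NaNH2 (3.0 equiv), NH3 (l), −33 °C; then 2, Et2O, −33 °C; NH4Cl, pentane extraction, distillation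
Reagents that add atoms: none
Why: Twofold elimination of the chloroacetal with amide and deprotonation give the alkoxyacetylide, the standard entry to 1-alkoxyalkynes, and SN2 alkylation at the unhindered terminus of the primary allylic bromide gives the skipped enyne. Exactly three equivalents of amide are used so that no strong base remains to isomerise the product.

Step 2
Reactants: 5 methyl 2,4,6-trihydroxybenzoate
Product: 6 methyl 2,6-dihydroxy-4-methoxybenzoate
Conditions: MeI (1.05 equiv), K2CO3 (1.05 equiv), acetone, rt
Reagents that add atoms: iodomethane, CI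
Why: Williamson methylation under limiting base: the 4-hydroxyl, para to the ester, is the most acidic and the only one not held in a hydrogen bond to the ester, so its phenoxide should form and be alkylated first. The product is symmetric, so the two remaining hydroxyls need no differentiation yet.

Step 3
Reactants: 6 methyl 2,6-dihydroxy-4-methoxybenzoate
Product: 7 methyl 3-formyl-2,6-dihydroxy-4-methoxybenzoate
Conditions: Cl2CHOMe (1.2 equiv), TiCl4 (3 equiv), CH2Cl2, −78 → 0 °C; then H2O
Reagents that add atoms: dichloromethyl methyl ether (formyl carbon), COC(Cl)Cl; water (formyl oxygen on hydrolysis), O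
Why: Rieche formylation, in which the titanium phenoxide directs the electrophile to the ortho carbon. C3 and C5 of 6 are equivalent, so only one regioisomer can form, and the first formyl group deactivates the ring against a second.

Step 4
Reactants: 7 methyl 3-formyl-2,6-dihydroxy-4-methoxybenzoate; 8 acrolein
Product: 9 methyl 3-formyl-7-hydroxy-5-methoxy-2H-chromene-8-carboxylate
Conditions: 8 (3 equiv), K2CO3 (1 equiv), 1,4-dioxane, 100 °C
Reagents that add atoms: none
Why: Oxa-Michael addition of the phenoxide to the enal followed by intramolecular aldol condensation, the standard salicylaldehyde–enal chromene annulation. Only the hydroxyl flanked by the formyl group can close the ring, which differentiates the two phenols; addition of the other phenol is reversible.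

Step 5
Reactants: 9 methyl 3-formyl-7-hydroxy-5-methoxy-2H-chromene-8-carboxylate
Product: 10 methyl 3-formyl-5-methoxy-7-[(triisopropylsilyl)oxy]-2H-chromene-8-carboxylate
Conditions: iPr3SiOTf (1.2 equiv), 2,6-lutidine (2 equiv), CH2Cl2, 0 °C
Reagents that add atoms: triisopropylsilyl trifluoromethanesulfonate, CC(C)[Si](C(C)C)(C(C)C)OS(=O)(=O)C(F)(F)F
Why: Silylation of the one remaining phenol. The bulky triisopropylsilyl ether is chosen because it must survive methanolic amine, borane, amide base and light, and because it resists O-to-O migration in step 12.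

Step 6
Reactants: 10 methyl 3-formyl-5-methoxy-7-[(triisopropylsilyl)oxy]-2H-chromene-8-carboxylate
Product: 11 5-methoxy-8-(methoxycarbonyl)-7-[(triisopropylsilyl)oxy]-2H-chromene-3-carboxylic acid
Conditions: NaClO2, NaH2PO4, 2-methyl-2-butene, tBuOH/THF/H2O, rt
Reagents that add atoms: sodium chlorite, [Na+].[O-]Cl=O
Why: Pinnick oxidation converts the conjugated aldehyde into the acid without touching the alkene or the electron-rich ring. The alkene scavenger removes hypochlorous acid before it can chlorinate C6.

Step 7
Reactants: 11 5-methoxy-8-(methoxycarbonyl)-7-[(triisopropylsilyl)oxy]-2H-chromene-3-carboxylic acid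
Product: 12 (3S)-5-methoxy-8-(methoxycarbonyl)-7-[(triisopropylsilyl)oxy]chromane-3-carboxylic acid
Conditions: [Ir(cod)(SIPHOX)]BArF (spiro phosphine–oxazoline ligand, antipode chosen for (S)-12; 1 mol %), H2 (6 atm), Et3N (0.5 equiv), MeOH, 45 °C
Reagents that add atoms: none
Why: Carboxylate-directed asymmetric hydrogenation of a cyclic α,β-unsaturated acid, a reaction known for 2H-chromene-3-carboxylic acids. The metal binds the carboxylate and delivers hydrogen to one face of C3=C4, which sets C3; the ligand antipode is chosen to give the (S)-acid, and the sense of induction is to be confirmed on the first batch. No hydrogenation-sensitive group is present yet.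

Step 8
Reactants: 12 (3S)-5-methoxy-8-(methoxycarbonyl)-7-[(triisopropylsilyl)oxy]chromane-3-carboxylic acid
Product: 13 methyl (3R)-3-(hydroxymethyl)-5-methoxy-7-[(triisopropylsilyl)oxy]chromane-8-carboxylate
Conditions: BH3·THF (2 equiv), THF, 0 °C → rt; MeOH
Reagents that add atoms: none
Why: Borane reduces the carboxylic acid through its acyloxyborane much faster than the hindered, electron-rich aryl ester, and the stereocentre is not enolisable under these conditions.

Step 9
Reactants: 13 methyl (3R)-3-(hydroxymethyl)-5-methoxy-7-[(triisopropylsilyl)oxy]chromane-8-carboxylate; 14 1-(triphenylphosphoranylidene)propan-2-one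
Product: 16 methyl (3R)-5-methoxy-3-[(1E)-3-oxobut-1-en-1-yl]-7-[(triisopropylsilyl)oxy]chromane-8-carboxylate, via aldehyde 15 (not isolated)
Conditions: Dess–Martin periodinane, NaHCO3, CH2Cl2, 0 °C → rt; then 14 (2.5 equiv), rt
Reagents that add atoms: none
Why: Dess–Martin oxidation under bicarbonate buffer gives the α-branched aldehyde without base, and the stabilised ylide is added to the same flask so that the configurationally labile aldehyde is consumed at once. The stabilised Wittig reaction should give the E-enone, and the weakly basic ylide should leave C3 intact.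

Step 10
Reactants: 16 methyl (3R)-5-methoxy-3-[(1E)-3-oxobut-1-en-1-yl]-7-[(triisopropylsilyl)oxy]chromane-8-carboxylate
Product: 18 methyl (3R)-3-[(1E)-4-diazo-3-oxobut-1-en-1-yl]-5-methoxy-7-[(triisopropylsilyl)oxy]chromane-8-carboxylate, via trifluoroacetyl ketone 17 (not isolated)
Conditions: LiN(SiMe3)2 (1.1 equiv), THF, −78 °C; CF3CO2CH2CF3 (1.2 equiv); aq. HCl work-up; then MeSO2N3 (1.5 equiv), Et3N (1.5 equiv), H2O (1 equiv), MeCN, rt
Reagents that add atoms: methanesulfonyl azide, CS(=O)(=O)N=[N+]=[N-]
Why: Detrifluoroacetylative diazo transfer: kinetic deprotonation of the enone at the methyl group, Claisen acylation to the activated diketone, then diazo transfer with loss of the trifluoroacetyl group. This avoids adding a diazoalkane across the enone, and the kinetic base does not touch the γ-hydrogen at C3.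

Step 11
Reactants: 18 methyl (3R)-3-[(1E)-4-diazo-3-oxobut-1-en-1-yl]-5-methoxy-7-[(triisopropylsilyl)oxy]chromane-8-carboxylate; 4 1-methoxy-5-methylhex-4-en-1-yne
Product: 23 methyl (3R)-3-[2-hydroxy-4-methoxy-3-(3-methylbut-2-en-1-yl)phenyl]-5-methoxy-7-[(triisopropylsilyl)oxy]chromane-8-carboxylate, via vinylketene 19 (not isolated), via cyclobutenone 20 (not isolated), via dienylketene 21 (not isolated), via cyclohexadienone 22 (not isolated)
Conditions: 4 (3 equiv), ClCH2CH2Cl (degassed), hν (300 nm), rt; then 80 °C
Reagents that add atoms: none
Why: Light expels N2 from 18 with 1,2-shift of the alkenyl group (Wolff rearrangement) to give vinylketene 19, whose ketene C=C adds [2+2] to ynol ether 4 to give 20. Heating opens the four-membered ring of 20 by 4π electrocyclic cleavage to dienylketene 21, which closes ring B by 6π electrocyclisation (C1'–C2' bond) to 22 and tautomerises to phenol 23. The closest known reaction type is the diazo-ketone variant of the Danheiser benzannulation with alkoxy- and siloxyalkynes, which has been applied to α'-diazo enones. The regiochemistry is secured by the polarisation of 4: its nucleophilic prenyl-bearing carbon attacks the electrophilic ketene carbon while oxygen stabilises positive charge on the other alkyne carbon, so the ketene oxygen ends as 2'-OH next to the prenyl group and the methoxy group lands on C4'. Chemoselectivity for the triple bond over the prenyl alkene follows from the far higher nucleophilicity of an ynol ether towards ketenes, and the E-alkene set in step 9 places C1' within reach of the ketene carbon for the 6π closure. No new stereocentre survives, since those at the ring carbon of 20 and at C1' of 22 vanish on ring opening and tautomerisation, and C3 is a spectator because the 6π closure of 21 should outrun any hydrogen shift from the allylic C3–H. A methyl ynol ether is used because it cannot lose an alkene by retro-ene fragmentation at 80 °C.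

Step 12
Reactants: 23 methyl (3R)-3-[2-hydroxy-4-methoxy-3-(3-methylbut-2-en-1-yl)phenyl]-5-methoxy-7-[(triisopropylsilyl)oxy]chromane-8-carboxylate
Product: 24 2-[(3R)-8-(hydroxymethyl)-5-methoxy-7-[(triisopropylsilyl)oxy]chroman-3-yl]-5-methoxy-6-(3-methylbut-2-en-1-yl)phenol
Conditions: iBu2AlH (4 equiv), CH2Cl2, −78 → −20 °C; aq. potassium sodium tartrate
Reagents that add atoms: none
Why: Aluminium hydride reduction of the aryl ester to the benzylic alcohol. The free phenol only consumes one equivalent of hydride, the prenyl alkene and the silyl ether are inert, and the covalent aluminium alkoxide together with the bulky silyl group disfavours silyl migration.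

Step 13
Reactants: 24 2-[(3R)-8-(hydroxymethyl)-5-methoxy-7-[(triisopropylsilyl)oxy]chroman-3-yl]-5-methoxy-6-(3-methylbut-2-en-1-yl)phenol
Product: 25 (3R)-3-[2-hydroxy-4-methoxy-3-(3-methylbut-2-en-1-yl)phenyl]-5-methoxy-7-[(triisopropylsilyl)oxy]chromane-8-carbaldehyde
Conditions: MnO2 (activated, excess), CH2Cl2, rt
Reagents that add atoms: none
Why: MnO2 oxidises the electron-rich benzylic alcohol to the aldehyde and stops there. With O7 still silylated there is no free phenol ortho or para to the carbinol, so quinone methide pathways are closed.

Step 14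
Reactants: 25 (3R)-3-[2-hydroxy-4-methoxy-3-(3-methylbut-2-en-1-yl)phenyl]-5-methoxy-7-[(triisopropylsilyl)oxy]chromane-8-carbaldehyde
Product: 26 (3R)-7-hydroxy-3-[2-hydroxy-4-methoxy-3-(3-methylbut-2-en-1-yl)phenyl]-5-methoxychromane-8-carbaldehyde (target)
Conditions: Bu4NF (1.2 equiv), AcOH (1.2 equiv), THF, 0 °C
Reagents that add atoms: none
Why: Buffered fluoride cleaves the aryl silyl ether ortho to the formyl group and releases the hydrogen-bonded salicylaldehyde. The medium is neither acidic enough to cyclise the ortho-prenyl phenol nor basic enough to affect the aldehyde.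

## Compound list

1 | chloroacetaldehyde dimethyl acetal | COC(CCl)OC | starting material
2 | prenyl bromide (1-bromo-3-methylbut-2-ene) | CC(C)=CCBr | starting material
3 | sodium methoxyethynide | [Na+].[C-]#COC | intermediate
4 | 1-methoxy-5-methylhex-4-en-1-yne | COC#CCC=C(C)C | intermediate
5 | methyl 2,4,6-trihydroxybenzoate | COC(=O)c1c(O)cc(O)cc1O | starting material
6 | methyl 2,6-dihydroxy-4-methoxybenzoate | COC(=O)c1c(O)cc(OC)cc1O | intermediate
7 | methyl 3-formyl-2,6-dihydroxy-4-methoxybenzoate | COC(=O)c1c(O)cc(OC)c(C=O)c1O | intermediate
8 | acrolein | C=CC=O | starting material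
9 | methyl 3-formyl-7-hydroxy-5-methoxy-2H-chromene-8-carboxylate | O=CC1=Cc2c(OC)cc(O)c(C(=O)OC)c2OC1 | intermediate
10 | methyl 3-formyl-5-methoxy-7-[(triisopropylsilyl)oxy]-2H-chromene-8-carboxylate | O=CC1=Cc2c(OC)cc(O[Si](C(C)C)(C(C)C)C(C)C)c(C(=O)OC)c2OC1 | intermediate
11 | 5-methoxy-8-(methoxycarbonyl)-7-[(triisopropylsilyl)oxy]-2H-chromene-3-carboxylic acid | OC(=O)C1=Cc2c(OC)cc(O[Si](C(C)C)(C(C)C)C(C)C)c(C(=O)OC)c2OC1 | intermediate
12 | (3S)-5-methoxy-8-(methoxycarbonyl)-7-[(triisopropylsilyl)oxy]chromane-3-carboxylic acid | OC(=O)[C@@H]1COc2c(C(=O)OC)c(O[Si](C(C)C)(C(C)C)C(C)C)cc(OC)c2C1 | intermediate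
13 | methyl (3R)-3-(hydroxymethyl)-5-methoxy-7-[(triisopropylsilyl)oxy]chromane-8-carboxylate | OC[C@@H]1COc2c(C(=O)OC)c(O[Si](C(C)C)(C(C)C)C(C)C)cc(OC)c2C1 | intermediate
14 | 1-(triphenylphosphoranylidene)propan-2-one | CC(=O)C=P(c1ccccc1)(c1ccccc1)c1ccccc1 | starting material
15 | methyl (3S)-3-formyl-5-methoxy-7-[(triisopropylsilyl)oxy]chromane-8-carboxylate | O=C[C@@H]1COc2c(C(=O)OC)c(O[Si](C(C)C)(C(C)C)C(C)C)cc(OC)c2C1 | intermediate
16 | methyl (3R)-5-methoxy-3-[(1E)-3-oxobut-1-en-1-yl]-7-[(triisopropylsilyl)oxy]chromane-8-carboxylate | CC(=O)/C=C/[C@@H]1COc2c(C(=O)OC)c(O[Si](C(C)C)(C(C)C)C(C)C)cc(OC)c2C1 | intermediate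
17 | methyl (3R)-5-methoxy-3-[(1E)-6,6,6-trifluoro-3,5-dioxohex-1-en-1-yl]-7-[(triisopropylsilyl)oxy]chromane-8-carboxylate | O=C(CC(=O)C(F)(F)F)/C=C/[C@@H]1COc2c(C(=O)OC)c(O[Si](C(C)C)(C(C)C)C(C)C)cc(OC)c2C1 | intermediate
18 | methyl (3R)-3-[(1E)-4-diazo-3-oxobut-1-en-1-yl]-5-methoxy-7-[(triisopropylsilyl)oxy]chromane-8-carboxylate | [N-]=[N+]=CC(=O)/C=C/[C@@H]1COc2c(C(=O)OC)c(O[Si](C(C)C)(C(C)C)C(C)C)cc(OC)c2C1 | intermediate
19 | methyl (3R)-5-methoxy-3-[(1E)-4-oxobuta-1,3-dien-1-yl]-7-[(triisopropylsilyl)oxy]chromane-8-carboxylate (vinylketene) | O=C=C/C=C/[C@@H]1COc2c(C(=O)OC)c(O[Si](C(C)C)(C(C)C)C(C)C)cc(OC)c2C1 | intermediate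
20 | methyl (3R)-5-methoxy-3-{(E)-2-[2-methoxy-3-(3-methylbut-2-en-1-yl)-4-oxocyclobut-2-en-1-yl]ethenyl}-7-[(triisopropylsilyl)oxy]chromane-8-carboxylate (both epimers at the four-membered ring carbon) | COC1=C(CC=C(C)C)C(=O)C1/C=C/[C@@H]2COc3c(C(=O)OC)c(O[Si](C(C)C)(C(C)C)C(C)C)cc(OC)c3C2 | intermediate
21 | dienylketene: methyl (3R)-5-methoxy-3-[4-methoxy-5-(3-methylbut-2-en-1-yl)-6-oxohexa-1,3,5-trien-1-yl]-7-[(triisopropylsilyl)oxy]chromane-8-carboxylate (C6'=C1' trans; C3' and C6' cis about C4'=C5') | O=C=C(CC=C(C)C)/C(OC)=C\C=C\[C@@H]1COc2c(C(=O)OC)c(O[Si](C(C)C)(C(C)C)C(C)C)cc(OC)c2C1 | intermediate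
22 | methyl (3R)-5-methoxy-3-[4-methoxy-5-(3-methylbut-2-en-1-yl)-6-oxocyclohexa-2,4-dien-1-yl]-7-[(triisopropylsilyl)oxy]chromane-8-carboxylate (both epimers at the dienone sp3 carbon) | COC1=C(CC=C(C)C)C(=O)C(C=C1)[C@@H]2COc3c(C(=O)OC)c(O[Si](C(C)C)(C(C)C)C(C)C)cc(OC)c3C2 | intermediate
23 | methyl (3R)-3-[2-hydroxy-4-methoxy-3-(3-methylbut-2-en-1-yl)phenyl]-5-methoxy-7-[(triisopropylsilyl)oxy]chromane-8-carboxylate | COc1ccc([C@@H]2COc3c(C(=O)OC)c(O[Si](C(C)C)(C(C)C)C(C)C)cc(OC)c3C2)c(O)c1CC=C(C)C | intermediate
24 | 2-[(3R)-8-(hydroxymethyl)-5-methoxy-7-[(triisopropylsilyl)oxy]chroman-3-yl]-5-methoxy-6-(3-methylbut-2-en-1-yl)phenol | COc1ccc([C@@H]2COc3c(CO)c(O[Si](C(C)C)(C(C)C)C(C)C)cc(OC)c3C2)c(O)c1CC=C(C)C | intermediate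
25 | (3R)-3-[2-hydroxy-4-methoxy-3-(3-methylbut-2-en-1-yl)phenyl]-5-methoxy-7-[(triisopropylsilyl)oxy]chromane-8-carbaldehyde | COc1ccc([C@@H]2COc3c(C=O)c(O[Si](C(C)C)(C(C)C)C(C)C)cc(OC)c3C2)c(O)c1CC=C(C)C | intermediate
26 | (3R)-7-hydroxy-3-[2-hydroxy-4-methoxy-3-(3-methylbut-2-en-1-yl)phenyl]-5-methoxychromane-8-carbaldehyde | COc1ccc([C@@H]2COc3c(C=O)c(O)cc(OC)c3C2)c(O)c1CC=C(C)C | target

## Step count and least certain steps

Total step count: 14. Longest linear sequence: 13 steps (5 to 26, steps 2–14); ynol ether 4 is made in one step and joins at step 11.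

**Step 11 (key step).** The most likely failure is bimolecular loss of the vinylketene before it meets the alkyne: dimerisation, or capture by the phenol already formed. Other possibilities are light absorption by the aromatic rings slowing the Wolff rearrangement, and incomplete thermal opening of the methoxy-substituted four-membered ring. The fallback generates the same ketene thermally and slowly, without light or a diazo compound. It sets out from alcohol 13. Oxidation as in step 9 and methylenation with Ph3P=CH2 at −78 °C give methyl (3R)-3-ethenyl-5-methoxy-7-[(triisopropylsilyl)oxy]chromane-8-carboxylate F1. Cross-metathesis with but-3-enoic acid (second-generation Hoveyda–Grubbs catalyst, 1,4-benzoquinone additive, CH2Cl2, 40 °C) gives (3E)-4-[(3R)-5-methoxy-8-(methoxycarbonyl)-7-[(triisopropylsilyl)oxy]chroman-3-yl]but-3-enoic acid F2. Oxalyl chloride with catalytic DMF converts it into the corresponding but-3-enoyl chloride F3. Slow addition of Et3N to F3 and excess 4 in toluene dehydrochlorinates F3 to vinylketene 19. The route is rejoined there and continues through 20 to 23 on heating.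

**Step 9.** The risk is loss of configuration at C3 while the aldehyde waits for the ylide, either by enolisation or by reversible ring-opening elimination of the aryloxide. The fallback makes the stereocentre-bearing fragment the nucleophile, so that no carbonyl ever sits next to C3. It sets out from 13. Mitsunobu reaction with 1-phenyl-1H-tetrazole-5-thiol gives methyl (3S)-5-methoxy-3-{[(1-phenyl-1H-tetrazol-5-yl)sulfanyl]methyl}-7-[(triisopropylsilyl)oxy]chromane-8-carboxylate F4. Oxidation with (NH4)6Mo7O24/H2O2 gives the corresponding sulfone F5. Julia–Kocienski olefination with 2-methyl-1,3-dioxolane-2-carbaldehyde (KN(SiMe3)2, DME, −60 °C) gives methyl (3R)-5-methoxy-3-[(E)-2-(2-methyl-1,3-dioxolan-2-yl)ethenyl]-7-[(triisopropylsilyl)oxy]chromane-8-carboxylate F6. Mild ketal hydrolysis (pyridinium tosylate, wet acetone) returns to the route at enone 16.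

**Step 7.** Facial discrimination may be poor or turnover may stall, because C4 is flanked by the 5-methoxy group and the catalyst must bind a carboxylate beside a crowded ring. Slow methanolysis of the aryl silyl ether is a second risk. The fallback replaces asymmetric catalysis by resolution. It sets out from 11. Hydrogenation over Pd/C in EtOAc gives racemic 5-methoxy-8-(methoxycarbonyl)-7-[(triisopropylsilyl)oxy]chromane-3-carboxylic acid F7. Crystallisation with 1-phenylethylamine as a single enantiomer gives the 1-phenylethylammonium salt of the (3S)-acid F8. The amine enantiomer is chosen by trial so that the salt of the wanted acid is the less soluble. Acidification returns to the route at 12.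

**Step 4.** The doubly hydrogen-bonded phenoxide may add sluggishly while acrolein polymerises, or the second phenol may remain added to the enal. The fallback uses an ester acceptor under amine catalysis and arrives directly at the acid oxidation level. It sets out from 7. Reaction with tert-butyl acrylate and DABCO gives 3-tert-butyl 8-methyl 7-hydroxy-5-methoxy-2H-chromene-3,8-dicarboxylate F9. Silylation as in step 5 gives 3-tert-butyl 8-methyl 5-methoxy-7-[(triisopropylsilyl)oxy]-2H-chromene-3,8-dicarboxylate F10. Cleavage of the tert-butyl ester with CF3CO2H in CH2Cl2 returns to the route at 11, which also bypasses steps 5 and 6.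

**Step 12.** The silyl group may migrate from the phenolic oxygen to the new benzylic alkoxide; expulsion of silanolate and hydride capture of the resulting quinone methide would then over-reduce C8 to a methyl group. The fallback removes the silyl group first. It sets out from 23. Bu4NF gives methyl (3R)-7-hydroxy-3-[2-hydroxy-4-methoxy-3-(3-methylbut-2-en-1-yl)phenyl]-5-methoxychromane-8-carboxylate F11. LiAlH4 in THF reduces the salicylate through its phenoxide to 2-[(3R)-7-hydroxy-8-(hydroxymethyl)-5-methoxychroman-3-yl]-5-methoxy-6-(3-methylbut-2-en-1-yl)phenol F12. MnO2 oxidation of the ortho-hydroxybenzyl alcohol returns to the route at 26.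

## Further compounds

F1 | step 11 | methyl (3R)-3-ethenyl-5-methoxy-7-[(triisopropylsilyl)oxy]chromane-8-carboxylate | C=C[C@@H]1COc2c(C(=O)OC)c(O[Si](C(C)C)(C(C)C)C(C)C)cc(OC)c2C1
F2 | step 11 | (3E)-4-[(3R)-5-methoxy-8-(methoxycarbonyl)-7-[(triisopropylsilyl)oxy]chroman-3-yl]but-3-enoic acid | OC(=O)C/C=C/[C@@H]1COc2c(C(=O)OC)c(O[Si](C(C)C)(C(C)C)C(C)C)cc(OC)c2C1
F3 | step 11 | (3E)-4-[(3R)-5-methoxy-8-(methoxycarbonyl)-7-[(triisopropylsilyl)oxy]chroman-3-yl]but-3-enoyl chloride | ClC(=O)C/C=C/[C@@H]1COc2c(C(=O)OC)c(O[Si](C(C)C)(C(C)C)C(C)C)cc(OC)c2C1
F4 | step 9 | methyl (3S)-5-methoxy-3-{[(1-phenyl-1H-tetrazol-5-yl)sulfanyl]methyl}-7-[(triisopropylsilyl)oxy]chromane-8-carboxylate | c1ccc(cc1)-n1nnnc1SC[C@@H]2COc3c(C(=O)OC)c(O[Si](C(C)C)(C(C)C)C(C)C)cc(OC)c3C2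
F5 | step 9 | methyl (3S)-5-methoxy-3-{[(1-phenyl-1H-tetrazol-5-yl)sulfonyl]methyl}-7-[(triisopropylsilyl)oxy]chromane-8-carboxylate | O=S(=O)(C[C@@H]2COc3c(C(=O)OC)c(O[Si](C(C)C)(C(C)C)C(C)C)cc(OC)c3C2)c1nnnn1-c1ccccc1
F6 | step 9 | methyl (3R)-5-methoxy-3-[(E)-2-(2-methyl-1,3-dioxolan-2-yl)ethenyl]-7-[(triisopropylsilyl)oxy]chromane-8-carboxylate | CC1(OCCO1)/C=C/[C@@H]2COc3c(C(=O)OC)c(O[Si](C(C)C)(C(C)C)C(C)C)cc(OC)c3C2
F7 | step 7 | racemic 5-methoxy-8-(methoxycarbonyl)-7-[(triisopropylsilyl)oxy]chromane-3-carboxylic acid | OC(=O)C1COc2c(C(=O)OC)c(O[Si](C(C)C)(C(C)C)C(C)C)cc(OC)c2C1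
F8 | step 7 | 1-phenylethylammonium (3S)-5-methoxy-8-(methoxycarbonyl)-7-[(triisopropylsilyl)oxy]chromane-3-carboxylate (one enantiomer of the amine; the SMILES omits its configuration) | [O-]C(=O)[C@@H]1COc2c(C(=O)OC)c(O[Si](C(C)C)(C(C)C)C(C)C)cc(OC)c2C1.CC([NH3+])c1ccccc1
F9 | step 4 | 3-tert-butyl 8-methyl 7-hydroxy-5-methoxy-2H-chromene-3,8-dicarboxylate | CC(C)(C)OC(=O)C1=Cc2c(OC)cc(O)c(C(=O)OC)c2OC1
F10 | step 4 | 3-tert-butyl 8-methyl 5-methoxy-7-[(triisopropylsilyl)oxy]-2H-chromene-3,8-dicarboxylate | CC(C)(C)OC(=O)C1=Cc2c(OC)cc(O[Si](C(C)C)(C(C)C)C(C)C)c(C(=O)OC)c2OC1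
F11 | step 12 | methyl (3R)-7-hydroxy-3-[2-hydroxy-4-methoxy-3-(3-methylbut-2-en-1-yl)phenyl]-5-methoxychromane-8-carboxylate | COc1ccc([C@@H]2COc3c(C(=O)OC)c(O)cc(OC)c3C2)c(O)c1CC=C(C)C
F12 | step 12 | 2-[(3R)-7-hydroxy-8-(hydroxymethyl)-5-methoxychroman-3-yl]-5-methoxy-6-(3-methylbut-2-en-1-yl)phenol | COc1ccc([C@@H]2COc3c(CO)c(O)cc(OC)c3C2)c(O)c1CC=C(C)C
A1 | alternative 1 | methyl 5-methoxy-7-[(triisopropylsilyl)oxy]-2H-chromene-8-carboxylate | C1=Cc2c(OC)cc(O[Si](C(C)C)(C(C)C)C(C)C)c(C(=O)OC)c2OC1
A2 | alternative 1 | 2-methoxy-1,4-benzoquinone | COC1=CC(=O)C=CC1=O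
A3 | alternative 1 | cis-fused pterocarpan with 5'-OH, 4'-OMe, 5-OMe, 7-O-triisopropylsilyl and 8-CO2Me (isoflavan numbering) | COc1cc2O[C@H]3c4c(OC)cc(O[Si](C(C)C)(C(C)C)C(C)C)c(C(=O)OC)c4OC[C@H]3c2cc1O
A4 | alternative 2 | [4-methoxy-2-(methoxymethoxy)-3-(3-methylbut-2-en-1-yl)phenyl]lithium | [Li]c1ccc(OC)c(CC=C(C)C)c1OCOC
A5 | alternative 2 | 4,4,5,5-tetramethyl-2-vinyl-1,3,2-dioxaborolane | C=CB1OC(C)(C)C(C)(C)O1
A6 | alternative 2 | 2-[3-bromo-2,6-bis(tert-butyldimethylsilyloxy)-4-methoxyphenyl]-1,3-dioxolane | Brc1c(O[Si](C)(C)C(C)(C)C)c(C2OCCO2)c(O[Si](C)(C)C(C)(C)C)cc1OC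
A7 | alternative 2 | secondary benzylic pinacol boronate with ring B and boron on C3 and the ring A aryl on C4 | COc1ccc([C@@H](Cc2c(O[Si](C)(C)C(C)(C)C)c(C3OCCO3)c(O[Si](C)(C)C(C)(C)C)cc2OC)B2OC(C)(C)C(C)(C)O2)c(OCOC)c1CC=C(C)C
A8 | alternative 3 | acyclic 2-methoxyacryloyl diazo ketone with the ynol ether tethered through O1 and ring B on C3 | COc1ccc([C@@H](CC(=[N+]=[N-])C(=O)C(OC)=C)COC#CCO[Si](C)(C)C(C)(C)C)c(OCOC)c1CC=C(C)C
A9 | alternative 3 | (R)-isoflavan with free 7-OH, 8-CH2O-tert-butyldimethylsilyl and 2'-O-methoxymethyl | COc1ccc([C@@H]2COc3c(CO[Si](C)(C)C(C)(C)C)c(O)cc(OC)c3C2)c(OCOC)c1CC=C(C)C
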